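## Retrosynthetic overview

- The depside C(=O)–O bond, from the ring A C1 carbonyl to ring B O4, is cut first. This gives an O2-benzyl ring A keto acid and a ring B phenol carrying a benzyl ester. Both benzyl groups fall in one final hydrogenolysis.
- The strategy rests on one feature shared by ring A and ring B. The 2-oxoheptyl CH2 is bonded to C6, ortho to the C1 carboxyl, and the other ortho carbon C2 bears oxygen (OH in ring A, OMe in ring B). The carboxyl group itself can therefore steer a metal to the only free ortho C–H.
- Each C6–CH2 bond is cut back to a 2,4-dioxygenated benzoic acid and one common hexanoyl-derived sulfoxonium ylide (Cp*Rh-catalysed C–H acylmethylation).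
- Ring order: both benzene rings are bought. The only rings made are two temporary 3-pentylisocoumarin lactones, that of ring B first (step 3) and that of ring A second (step 8). Each is reopened with hydroxide to the keto acid.

Key step: step 3

Remark: the target has no stereocentre and no alkene geometry to control; keto acids 10 and 15 are drawn open-chain although each may sit partly as its cyclic lactol, which does not change how their carboxylates react.

## Route

Step 1
Reactants: 1 trimethylsulfoxonium iodide; 2 hexanoyl chloride
Product: 4 1-[dimethyl(oxo)-lambda6-sulfanylidene]heptan-2-one, via dimethylsulfoxonium methylide 3 (not isolated)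
Conditions: 1 (3 equiv), KOtBu (3 equiv), THF, reflux, 2 h; then 2 (1 equiv), 0 °C to rt
Reagents that add atoms: none
Why: The Corey–Chaykovsky methylide 3 is C-acylated by the acid chloride and a second equivalent of 3 removes the now acidic alpha proton, which is the standard acylation route to carbonyl-stabilised sulfoxonium ylides.

Step 2
Reactants: 5 4-hydroxy-2-methoxybenzoic acid
Product: 7 2-methoxy-4-(triisopropylsilyloxy)benzoic acid, via bis-silylated ester 6 (not isolated)
Conditions: TIPSCl (2.3 equiv), imidazole (5 equiv), DMF, rt; then K2CO3, MeOH–H2O, same flask, rt; 1 M HCl to pH 4, 0 °C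
Reagents that add atoms: triisopropylsilyl chloride, CC(C)[Si](Cl)(C(C)C)C(C)C
Why: Imidazole-promoted silylation caps both acidic oxygens, and the far more electrophilic silyl ester of 6 is then cleaved by mild carbonate while the hindered aryl triisopropylsilyl ether should stay on (selective silyl ester hydrolysis).

Step 3
Reactants: 7 2-methoxy-4-(triisopropylsilyloxy)benzoic acid; 4 1-[dimethyl(oxo)-lambda6-sulfanylidene]heptan-2-one
Product: 9 8-methoxy-3-pentyl-6-(triisopropylsilyloxy)-1H-isochromen-1-one, via ring B keto acid 8 (not isolated)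
Conditions: 4 (1.5 equiv), [Cp*RhCl2]2 (2.5 mol %), AgSbF6 (10 mol %), NaOAc (30 mol %), DCE, 100 °C, sealed tube, N2
Reagents that add atoms: none
Why: Acetate-assisted concerted metalation–deprotonation of the rhodium carboxylate of 7 gives a five-membered rhodacycle at C6, ylide 4 binds through carbon and loses dimethyl sulfoxide to leave a rhodium carbene, and migratory insertion of the aryl group followed by protodemetalation forms the ring B C6–CH2 bond of keto acid 8. The closest known reaction type is the ortho C–H acylmethylation and annulation of benzoic acids with sulfoxonium ylides or alpha-diazo ketones, catalysed by trivalent rhodium or divalent ruthenium, which gives 3-substituted isocoumarins. The one new ring, the six-membered enol lactone, closes by 6-exo-trig addition of the carboxyl oxygen to the ketone carbonyl of 8 and loss of water from the lactol, helped by heat and the Lewis acidic cationic metal. No stereocentre is formed. The step needs site selectivity and a single functionalisation, and the substrate secures both because C2 carries the methoxy group, C6–H is the only C–H ortho to the directing carboxylate, and lactonisation then consumes the directing group. The silyl ether keeps O4 away from O–H insertion of the carbene and from binding to rhodium.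

Step 4
Reactants: 9 8-methoxy-3-pentyl-6-(triisopropylsilyloxy)-1H-isochromen-1-one
Product: 10 4-hydroxy-2-methoxy-6-(2-oxoheptyl)benzoic acid
Conditions: KOH (6 equiv), EtOH–H2O, reflux; then 1 M HCl to pH 3, 0 °C
Reagents that add atoms: potassium hydroxide, [K+].[OH-]
Why: In this saponification of the enol lactone, hydroxide adds to C1, the released enolate tautomerises to the ketone and the carboxylate cannot reclose in base, while hydroxide attack at silicon strips the aryl silyl ether, whose phenoxide leaves readily because it stands para to the carbonyl.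

Step 5
Reactants: 10 4-hydroxy-2-methoxy-6-(2-oxoheptyl)benzoic acid
Product: 11 benzyl 4-hydroxy-2-methoxy-6-(2-oxoheptyl)benzoate
Conditions: BnBr (1.05 equiv), KHCO3 (1.1 equiv), DMF, rt
Reagents that add atoms: benzyl bromide, BrCc1ccccc1
Why: Bicarbonate deprotonates only the carboxylic acid and not the much less acidic phenol or the benzylic ketone CH2, so SN2 O-alkylation of the carboxylate should give the benzyl ester with O4 left free.

Step 6
Reactants: 12 2-hydroxy-4-methoxybenzoic acid
Product: 13 benzyl 2-(benzyloxy)-4-methoxybenzoate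
Conditions: BnBr (2.4 equiv), K2CO3 (3 equiv), DMF, 60 °C
Reagents that add atoms: benzyl bromide, BrCc1ccccc1
Why: Exhaustive Williamson-type alkylation benzylates the carboxylate and, on warming, the hydrogen-bonded ortho phenol.

Step 7
Reactants: 13 benzyl 2-(benzyloxy)-4-methoxybenzoate
Product: 14 2-(benzyloxy)-4-methoxybenzoic acid
Conditions: KOH (3 equiv), MeOH–THF–H2O, reflux; then 1 M HCl to pH 2
Reagents that add atoms: potassium hydroxide, [K+].[OH-]
Why: Ordinary ester saponification of a benzoate with only one ortho substituent frees the directing carboxyl group and leaves the benzyl aryl ether untouched.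

Step 8
Reactants: 14 2-(benzyloxy)-4-methoxybenzoic acid; 4 1-[dimethyl(oxo)-lambda6-sulfanylidene]heptan-2-one
Product: 16 8-(benzyloxy)-6-methoxy-3-pentyl-1H-isochromen-1-one, via ring A keto acid 15 (not isolated)
Conditions: 4 (1.5 equiv), [Cp*RhCl2]2 (2.5 mol %), AgSbF6 (10 mol %), NaOAc (30 mol %), DCE, 100 °C, sealed tube, N2
Reagents that add atoms: none
Why: This is the same carboxylate-directed C–H acylmethylation and annulation as step 3, with C2 blocked by the benzyloxy group so that only C6–H can be metalated, and the neutral lactone should be easy to separate from catalyst and unreacted acid.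

Step 9
Reactants: 16 8-(benzyloxy)-6-methoxy-3-pentyl-1H-isochromen-1-one
Product: 15 2-(benzyloxy)-4-methoxy-6-(2-oxoheptyl)benzoic acid
Conditions: KOH (5 equiv), EtOH–H2O, reflux; then 1 M HCl to pH 3, 0 °C
Reagents that add atoms: potassium hydroxide, [K+].[OH-]
Why: Saponification of the enol lactone gives the keto carboxylate, which stays open in base, so the keto acid that step 8 only passed through is now isolated after cold acidification, with the benzyl and methyl ethers inert to hydroxide.

Step 10
Reactants: 15 2-(benzyloxy)-4-methoxy-6-(2-oxoheptyl)benzoic acid; 11 benzyl 4-hydroxy-2-methoxy-6-(2-oxoheptyl)benzoate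
Product: 17 benzyl 4-{[2-(benzyloxy)-4-methoxy-6-(2-oxoheptyl)benzoyl]oxy}-2-methoxy-6-(2-oxoheptyl)benzoate
Conditions: 15 (1.1 equiv), 11 (1.0 equiv), DCC (1.3 equiv), 4-(dimethylamino)pyridinium tosylate (0.3 equiv), CH2Cl2, 0 °C to rt
Reagents that add atoms: none
Why: Steglich-type carbodiimide esterification is the usual way to join a 2,6-disubstituted benzoic acid to a phenol in depside work, the buffered DMAP salt and low temperature keep enolisation of the side-chain ketone slow, and any acid that does reclose only returns 16, which re-enters at step 9.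

Step 11
Reactants: 17 benzyl 4-{[2-(benzyloxy)-4-methoxy-6-(2-oxoheptyl)benzoyl]oxy}-2-methoxy-6-(2-oxoheptyl)benzoate
Product: 18 4-{[2-hydroxy-4-methoxy-6-(2-oxoheptyl)benzoyl]oxy}-2-methoxy-6-(2-oxoheptyl)benzoic acid (target)
Conditions: H2 (1 atm), Pd/C (10 wt %), EtOAc, rt
Reagents that add atoms: none
Why: Catalytic hydrogenolysis cleaves the benzyl ester and the benzyl aryl ether under neutral conditions, which should leave the two non-conjugated ketones, the aryl ester and the methyl ethers untouched.

## Compound list

1 | trimethylsulfoxonium iodide | C[S+](C)(C)=O.[I-] | starting material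
2 | hexanoyl chloride | CCCCCC(=O)Cl | starting material
3 | dimethylsulfoxonium methylide | C=S(C)(C)=O | intermediate
4 | 1-[dimethyl(oxo)-lambda6-sulfanylidene]heptan-2-one | CCCCCC(=O)C=S(C)(C)=O | intermediate
5 | 4-hydroxy-2-methoxybenzoic acid | COc1cc(O)ccc1C(=O)O | starting material
6 | triisopropylsilyl 2-methoxy-4-(triisopropylsilyloxy)benzoate (bis-silylated ester) | COc1cc(O[Si](C(C)C)(C(C)C)C(C)C)ccc1C(=O)O[Si](C(C)C)(C(C)C)C(C)C | intermediate
7 | 2-methoxy-4-(triisopropylsilyloxy)benzoic acid | COc1cc(O[Si](C(C)C)(C(C)C)C(C)C)ccc1C(=O)O | intermediate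
8 | 2-methoxy-6-(2-oxoheptyl)-4-(triisopropylsilyloxy)benzoic acid (ring B keto acid) | CCCCCC(=O)Cc1cc(O[Si](C(C)C)(C(C)C)C(C)C)cc(OC)c1C(=O)O | intermediate
9 | 8-methoxy-3-pentyl-6-(triisopropylsilyloxy)-1H-isochromen-1-one | CCCCCC1=Cc2cc(O[Si](C(C)C)(C(C)C)C(C)C)cc(OC)c2C(=O)O1 | intermediate
10 | 4-hydroxy-2-methoxy-6-(2-oxoheptyl)benzoic acid | CCCCCC(=O)Cc1cc(O)cc(OC)c1C(=O)O | intermediate
11 | benzyl 4-hydroxy-2-methoxy-6-(2-oxoheptyl)benzoate | CCCCCC(=O)Cc1cc(O)cc(OC)c1C(=O)OCc1ccccc1 | intermediate
12 | 2-hydroxy-4-methoxybenzoic acid | COc1ccc(C(=O)O)c(O)c1 | starting material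
13 | benzyl 2-(benzyloxy)-4-methoxybenzoate | COc1ccc(C(=O)OCc2ccccc2)c(OCc2ccccc2)c1 | intermediate
14 | 2-(benzyloxy)-4-methoxybenzoic acid | COc1ccc(C(=O)O)c(OCc2ccccc2)c1 | intermediate
15 | 2-(benzyloxy)-4-methoxy-6-(2-oxoheptyl)benzoic acid (ring A keto acid) | CCCCCC(=O)Cc1cc(OC)cc(OCc2ccccc2)c1C(=O)O | intermediate
16 | 8-(benzyloxy)-6-methoxy-3-pentyl-1H-isochromen-1-one | CCCCCC1=Cc2cc(OC)cc(OCc3ccccc3)c2C(=O)O1 | intermediate
17 | benzyl 4-{[2-(benzyloxy)-4-methoxy-6-(2-oxoheptyl)benzoyl]oxy}-2-methoxy-6-(2-oxoheptyl)benzoate | CCCCCC(=O)Cc1cc(OC)cc(OCc2ccccc2)c1C(=O)Oc1cc(CC(=O)CCCCC)c(C(=O)OCc2ccccc2)c(OC)c1 | intermediate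
18 | 4-{[2-hydroxy-4-methoxy-6-(2-oxoheptyl)benzoyl]oxy}-2-methoxy-6-(2-oxoheptyl)benzoic acid | CCCCCC(=O)Cc1cc(OC)cc(O)c1C(=O)Oc1cc(CC(=O)CCCCC)c(C(=O)O)c(OC)c1 | target

## Step count and risks

Total step count: 11.
Longest linear sequence: 6 steps (steps 6, 7, 8, 9, 10, 11). The ring B branch (steps 2, 3, 4, 5, 10, 11) and the branch that begins with the ylide (steps 1, 3, 4, 5, 10, 11) are equally long.

**Risk at step 3.** The ortho methoxy group twists the carboxylate out of the ring plane, so cyclometalation may be slow. Ylide decomposition, protodecarboxylation of the electron-rich acid or loss of the silyl group under the cationic conditions could then overtake the coupling.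

The fallback sets out from 7 and comes back at 9. It replaces catalytic C–H activation by stoichiometric metalation and alkyne annulation.
- The lithium carboxylate of 7 is lithiated at C6 with s-BuLi/TMEDA (2.2 equiv) in THF at −78 °C. Metalation ortho to the carboxylate should win because C3 lies between two ethers, one of them very bulky.
- Quenching with I2 gives 6-iodo-2-methoxy-4-(triisopropylsilyloxy)benzoic acid F1.
- F1 is heated with hept-1-yne, Pd(PPh3)4, ZnCl2 and Et3N in DMF at 100 °C. Sonogashira-type coupling followed by 6-endo-dig addition of the carboxylate to the activated alkyne then delivers 9.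

**Risk at step 8.** The hindered carboxylate may again bind and metalate weakly. In addition, the benzyl ether next to the carbonyl may be lost through Lewis acid assistance at 100 °C.

The fallback sets out from 14 and comes back at 16. It installs a stronger directing group that leaves during the annulation.
- Acid 14 is coupled with MeONH2·HCl (EDC·HCl, Et3N, CH2Cl2) to give 2-(benzyloxy)-N,4-dimethoxybenzamide F2.
- The N–H amide of F2 forms a robust five-membered rhodacycle at C6 under [Cp*RhCl2]2, AgSbF6 and PivOH in DCE at 100 °C, with ylide 4 as the carbene source.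
- After acylmethylation, the enol oxygen of the new ketone attacks the amide carbonyl under the acidic conditions and expels the methoxyamine unit. This closes the lactone of 16.

**Risk at step 10.** The activated acid may reclose onto the enol of its own ketone faster than the phenol attacks it. The crowded O-acylisourea may also rearrange by acyl migration to nitrogen.

The fallback sets out from 15 and comes back at 17. It masks the ring A ketone before the acid is activated.
- Acid 15 is alkylated with allyl bromide and KHCO3 in DMF to give allyl 2-(benzyloxy)-4-methoxy-6-(2-oxoheptyl)benzoate F3.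
- Noyori ketalisation (TMSOCH2CH2OTMS, cat. TMSOTf, CH2Cl2, −78 to −20 °C) gives allyl 2-(benzyloxy)-4-methoxy-6-[(2-pentyl-1,3-dioxolan-2-yl)methyl]benzoate F4.
- Tsuji–Trost deallylation (Pd(PPh3)4, morpholine, THF, rt) frees 2-(benzyloxy)-4-methoxy-6-[(2-pentyl-1,3-dioxolan-2-yl)methyl]benzoic acid F5, which has no enolisable ketone.
- F5 is joined to 11 with DCC and DMAP in CH2Cl2 to give benzyl 4-({2-(benzyloxy)-4-methoxy-6-[(2-pentyl-1,3-dioxolan-2-yl)methyl]benzoyl}oxy)-2-methoxy-6-(2-oxoheptyl)benzoate F6.
- Mild aqueous acid (PPTS, acetone–H2O, 50 °C) removes the dioxolane and gives 17.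

## Further compounds

F1 | step 3 | 6-iodo-2-methoxy-4-(triisopropylsilyloxy)benzoic acid | COc1cc(O[Si](C(C)C)(C(C)C)C(C)C)cc(I)c1C(=O)O
F2 | step 8 | 2-(benzyloxy)-N,4-dimethoxybenzamide | CONC(=O)c1ccc(OC)cc1OCc1ccccc1
F3 | step 10 | allyl 2-(benzyloxy)-4-methoxy-6-(2-oxoheptyl)benzoate | C=CCOC(=O)c1c(CC(=O)CCCCC)cc(OC)cc1OCc1ccccc1
F4 | step 10 | allyl 2-(benzyloxy)-4-methoxy-6-[(2-pentyl-1,3-dioxolan-2-yl)methyl]benzoate | C=CCOC(=O)c1c(CC2(CCCCC)OCCO2)cc(OC)cc1OCc1ccccc1
F5 | step 10 | 2-(benzyloxy)-4-methoxy-6-[(2-pentyl-1,3-dioxolan-2-yl)methyl]benzoic acid | O=C(O)c1c(CC2(CCCCC)OCCO2)cc(OC)cc1OCc1ccccc1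
F6 | step 10 | benzyl 4-({2-(benzyloxy)-4-methoxy-6-[(2-pentyl-1,3-dioxolan-2-yl)methyl]benzoyl}oxy)-2-methoxy-6-(2-oxoheptyl)benzoate | CCCCCC1(Cc2cc(OC)cc(OCc3ccccc3)c2C(=O)Oc2cc(CC(=O)CCCCC)c(C(=O)OCc3ccccc3)c(OC)c2)OCCO1
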